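Start from the product, the thing to foresee in theta and gamma, and ask how fast substrate turns into it at each c_reagent, because these two flasks differ in that charge.

| flask | substrate | reagent | free catalyst | remark | time |
|---|---|---|---|---|---|
| dawn | 24 mM | 53 mM | 1 mM | run made earlier |  |
| spring | 24 mM | 150 mM | 1 mM | run made earlier |  |
| theta | 24 mM | 96.0 mM | 1.0 mM |  | 4.0 min |
| gamma | 24 mM | 240 mM | 1.0 mM |  | 4.0 min |

| run | time / min | substrate / % | catalyst intermediate A / % | catalyst intermediate B / % | product / % |
|---|---|---|---|---|---|
| dawn | 0.833 | 88.9 | 2.7 | 2.6 | 5.4 |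
| dawn | 1.50 | 83.7 | 2.9 | 1.6 | 10.5 |
| dawn | 2.50 | 76.7 | 1.5 | 1.8 | 20.4 |
| dawn | 3.00 | 72.9 | 3.8 | 0.3 | 23.5 |
| dawn | 4.00 | 66.6 | 0.6 | 0.3 | 32.2 |
| spring | 0.833 | 87.6 | 1.7 | 0.6 | 13.8 |
| spring | 1.50 | 74.5 | 1.2 | 1.1 | 20.7 |
| spring | 2.50 | 64.1 | 1.7 | 0.7 | 33.8 |
| spring | 3.00 | 56.9 | 1.2 | 0.2 | 40.4 |
| spring | 4.00 | 47.8 | 1.7 | 2.7 | 49.9 |

(scatter of a reading: 1 percentage point)

- which of these there is most of at the end, counted by the substrate in it, theta (catalyst intermediate B / substrate / product / catalyst intermediate A)
- which of these there is most of at the end, counted by the substrate in it, gamma (catalyst intermediate B / substrate / product / catalyst intermediate A)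
- the largest of these amounts at the end, in percent of the substrate charged, theta
- the largest of these amounts at the end, in percent of the substrate charged, gamma



Read the substrate first: treat its fall as pseudo-first-order with a constant k, which gives 0.102 min⁻¹ in the dawn run and 0.185 min⁻¹ in the spring run. So 2.83 times the reagent yields 1.81 times the k. Draw k = kc·c_reagent/(c_reagent + Rh) through both points: the ceiling kc is 0.333 min⁻¹ and Rh is 121 mM, the half-saturation reagent, the c_reagent at which k reaches half of kc. This leaves substrate at 55.4% in theta and 41.2% in gamma, so the substrate way reckons gamma's product at 58.8%.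

Now repeat the reckoning from the product readings alone: the same curve drawn with 0.0972 min⁻¹ and 0.173 min⁻¹ has the ceiling 0.301 min⁻¹, which gives Rh as 111 mM and puts gamma's product at 56.1%. The substrate way cheats on this number, since it counts as product whatever sits on the catalyst, and the gap of 2.70% is less than the catalyst's share of 4.17%. Take the middle, 57.4%, for gamma, and keep 55.4% of substrate for theta.

The forecast names substrate in theta at 55% (52% to 58%) and product in gamma at 56% (51% to 62%), lower than mine, and widens gamma's range since “the saturation is defined by only two reagent levels”.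

The flask gives 54.7% of substrate in theta and 58.4% of product in gamma, with 40.4% of substrate left there.

    substrate + free catalyst → catalyst intermediate A (k = 11.0 M⁻¹ s⁻¹)
    reagent + catalyst intermediate A ⇌ catalyst intermediate B (K = 4.20 M⁻¹, k = 2.40 M⁻¹ s⁻¹)
    catalyst intermediate B → free catalyst + product (k = 0.380 s⁻¹)
    free catalyst → spent catalyst (k = 0.00170 s⁻¹)
    free catalyst ⇌ dormant form (K = 0.510, k = 0.130 s⁻¹)

Gamma's reagent stands at 1.99 times Rh, and its simulated substrate corresponds to k = 0.227 min⁻¹ against the 0.222 min⁻¹ reckoned from Rh; the difference in reagent takes 14 percentage points off the substrate between theta and gamma. Now take a neighbouring flask with gamma's charges but 0.40 mM of free catalyst: scaling the k from Rh with the catalyst charge gives 70.1% of substrate, and that flask holds more substrate than product, 72.3% against 27.0%.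

(The numbers in the tables come from a simulation for an exercise; the scatter is artificial.)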